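The runs come from a simulation for an exercise, noise included.

I began with the green run. At its last reading, at 6.00 min, it held 4% as J and 15% as Q against 14% as G, a ratio of 1.36.

| flask | E | D | remark | time |
|---|---|---|---|---|
| red | 5.1 mM | 1.5 equiv | run made earlier |  |
| green | 62 mM | 1.5 equiv | run made earlier |  |
| Wednesday's | 80 mM | 1.50 equiv |  | 12 min |
| Monday's | 5.0 mM | 1.50 equiv |  | 12 min |
| Tuesday's | 12 mM | 1.50 equiv |  | 12 min |
| Sunday's | 30 mM | 1.50 equiv |  | 12 min |
| Friday's | 20 mM | 1.50 equiv |  | 12 min |

| run | time / min | G / % | J / % | Q / % |
|---|---|---|---|---|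
| red | 0.500 | 3 | 0 | 0 |
| red | 1.50 | 1 | 0 | 1 |
| red | 3.00 | 0 | 2 | 0 |
| red | 4.00 | 2 | 0 | 0 |
| red | 6.00 | 5 | 3 | 1 |
| green | 0.500 | 3 | 0 | 3 |
| green | 1.50 | 6 | 0 | 1 |
| green | 3.00 | 10 | 1 | 3 |
| green | 4.00 | 10 | 1 | 11 |
| green | 6.00 | 14 | 4 | 15 |

(readings scatter by 1.5 percentage points)

- a species is counted by the E in it: one Q counts as two
- the share counts what is present at the end, not what went on to other products

* the flasks by share of G in all that became G or J or Q, highest first, at 12 min (Wednesday's / Monday's / Tuesday's / Sunday's / Friday's)
* the share of G in all that became G or J or Q of the flask you put first, at 12 min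
* the share of G in all that became G or J or Q of the flask you put last, at 12 min

I supposed that E and D make G, and that G is then lost to partners present in proportion to the charge of E, since the equivalents of D are held. So the ratio of J and Q to G should grow with charge times time, and I folded the givens into one number:

burden = green ratio × (E charged / 62 mM) × (time / 6.00 min)

share of G, its selectivity = 1 / (1 + burden)

Monday's: burden 0.219, share 82.0%

Wednesday's: burden 3.50, share 22.2%

The burden is the J and Q expected per G in a flask. At one common time it follows the charge, so I ranked the flasks from the lowest charge of E to the highest.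

Was one number enough? The red run could not tell me. The red run's burden at 6.00 min was 0.112, but its last readings of 5%, 3% and 1% stood too near the scatter of 1.5 percentage points to test it. I also trusted Wednesday's less. Its burden exceeded 1, so I expected E and D to fall from their charges and the ratio to drift.

The forecast gave Monday's > Tuesday's > Friday's > Sunday's > Wednesday's, with 78% and 21%, holding that “more dilute flasks should therefore keep more G”. My order was the same, and my two shares differed slightly from its values.

The flasks gave Monday's > Tuesday's > Friday's > Sunday's > Wednesday's, with 82.9% and 23.4%.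

    E + D → Z + G (k = 0.00980 M⁻¹ s⁻¹)
    G + D → Z + J (k = 0.00720 M⁻¹ s⁻¹)
    E + G → Q (k = 0.0510 M⁻¹ s⁻¹)
    G → X (k = 1.20 × 10⁻⁶ s⁻¹)

The main reason for Monday's high share was the early hour of reading. Its burden of 0.219 had given 82.0%, beside the 82.9% found. The forecast's 78% belongs to this hour, and a much later reading of the same flask breaks it. Reading at 120 min instead of 12 min raised Monday's burden to 2.19 and my share fell to 31.3%. Monday's flask, left until 120 min, stood at 32.1% against 82.9% at 12 min.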